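## Retrosynthetic overview

1. Target ⇒ redox-neutral radical bicyclization of a type A bicyclo[3.3.1]nonane enol carrying C3 prenyl, C5 geranyl and endo C7 prenyl (the C3 radical closes the seven-membered ring, then a 5-exo closure gives the cyclopentane).
2. C3 prenyl ⇒ Stille coupling of a C3 bromide; endo C7 prenyl ⇒ retro-aldol/Wittig and 1,4-hydrogenation of a bromo adamantanol.
3. Bromo adamantanol ⇒ enantioselective phase-transfer alkylative dearomatization–Michael–aldol of 3-bromo-5-geranyl-2,4,6-trihydroxybenzophenone with 2-formyl-3-methylbut-2-enyl acetate; the bromine leaves the geranyl-bearing carbon as the only alkyl-bearing ring carbon.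
4. Arene ⇒ 2,4,6-trihydroxybenzophenone, geranyl bromide, NBS; enal ⇒ diethyl isopropylidenemalonate.
5. Ring order: trione ring (from the arene) → second carbocycle of the bicyclo[3.3.1]nonane (Michael) → temporary adamantane bridge (aldol, later cut) → seven-membered homoadamantane ring → cyclopentane.

Numbering used below: C1 benzoyl bridgehead, C2–C4 the 1,3-diketone carbons, C5 geranyl bridgehead, C6 CH2, C7, C8 CMe2, C9 bridging ketone. Prenyl = 3-methylbut-2-en-1-yl; geranyl = (2E)-3,7-dimethylocta-2,6-dien-1-yl.

In step 6, the pseudoenantiomer of the cinchona salt that gives the drawn sense at C5 is chosen by trial.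

## Route

Step 1
Reactants: 1 2,4,6-trihydroxybenzophenone; 2 geranyl bromide
Product: 3 3-geranyl-2,4,6-trihydroxybenzophenone
Conditions: KOH (10% aq.), 0 °C
Reagents that add atoms: none
Why: The phenolate of the acylphloroglucinol is C-alkylated at a free ring carbon by the allylic bromide (Friedel–Crafts-type C-allylation in aqueous base); one equivalent holds it at mono-alkylation and no stereocenter forms.

Step 2
Reactants: 3 3-geranyl-2,4,6-trihydroxybenzophenone
Product: 4 3-bromo-5-geranyl-2,4,6-trihydroxybenzophenone
Conditions: NBS (1.0 equiv), THF, −78 → 0 °C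
Reagents that add atoms: N-bromosuccinimide, O=C1CCC(=O)N1Br
Why: Electrophilic aromatic bromination takes the single free ring carbon far faster than the trisubstituted alkenes; the bromine blocks that carbon so that step 6 must alkylate the geranyl-bearing carbon, and it later serves as the coupling handle.

Step 3
Reactants: 5 diethyl 2-(propan-2-ylidene)malonate
Product: 6 2-(propan-2-ylidene)propane-1,3-diol
Conditions: i-Bu2AlH (4.5 equiv), CH2Cl2, −78 → 0 °C; aq. potassium sodium tartrate
Reagents that add atoms: none
Why: i-Bu2AlH reduces both conjugated esters in 1,2 fashion to the allylic diol without conjugate reduction (hydride reduction of esters).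

Step 4
Reactants: 6 2-(propan-2-ylidene)propane-1,3-diol
Product: 7 2-(hydroxymethyl)-3-methylbut-2-en-1-yl acetate
Conditions: MeC(OMe)3, PPTS (cat.), CH2Cl2, 23 °C; then H2O
Reagents that add atoms: trimethyl orthoacetate, CC(OC)(OC)OC; water, O
Why: The 1,3-diol forms a cyclic orthoester whose hydrolysis releases exactly one acetate (orthoester mono-acylation of a symmetric diol).

Step 5
Reactants: 7 2-(hydroxymethyl)-3-methylbut-2-en-1-yl acetate
Product: 8 2-formyl-3-methylbut-2-en-1-yl acetate
Conditions: MnO2, CH2Cl2, 23 °C
Reagents that add atoms: none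
Why: MnO2 oxidizes the remaining allylic alcohol selectively to the enal (allylic alcohol oxidation).

Step 6
Reactants: 4 3-bromo-5-geranyl-2,4,6-trihydroxybenzophenone; 8 2-formyl-3-methylbut-2-en-1-yl acetate
Product: 11 1-benzoyl-3-bromo-5-geranyl-8,8-dimethyl-3,7-(hydroxymethano)bicyclo[3.3.1]nonane-2,4,9-trione (bromo adamantanol), via dienone 9 (not isolated), via bicyclic aldehyde 10 (not isolated)
Conditions: N-(9-anthracenylmethyl)-O-allylcinchoninium or -cinchonidinium bromide (20 mol%, one pseudoenantiomer, chosen for the required face), CsOH·H2O, 4 Å molecular sieves, CH2Cl2, −50 °C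
Reagents that add atoms: none
Why: Enantioselective phase-transfer alkylative dearomatization–annulation: the chiral ammonium phenolate is C-alkylated by the allylic acetate at the only alkyl-bearing ring carbon (catalyst-selected face, sets C5), the benzoyl-bearing carbon then adds to the β,β-dimethyl enal (Michael, C1 fixed by the ring), and the bromo enolate closes onto the aldehyde (aldol), which only the endo C7 epimer can do, fixing C7, C3 and the carbinol carbon (hydroxyl away from the gem-dimethyl group).

Step 7
Reactants: 11 bromo adamantanol; 12 (2-methylallyl)triphenylphosphonium chloride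
Product: 14 1-benzoyl-3-bromo-5-geranyl-2-hydroxy-8,8-dimethyl-7-endo-(3-methylbuta-1,3-dien-1-yl)bicyclo[3.3.1]non-2-ene-4,9-dione, via ylide 13 (not isolated)
Conditions: KN(SiMe3)2 (excess), THF, −78 → 0 °C; aq. NH4Cl
Reagents that add atoms: none
Why: KN(SiMe3)2 turns the phosphonium salt into the ylide and deprotonates the carbinol of the adamantanol, whose alkoxide reopens the cage by retro-aldol (the reverse of the last event of step 6) to re-expose the endo formyl group beside the bromo enolate, and the semi-stabilized ylide olefinates this formyl group at low temperature before C7 can epimerize (Wittig olefination); C5 and C1 are untouched, C7 keeps its endo configuration, and both alkene isomers converge on the same prenyl group in step 8.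

Step 8
Reactants: 14 dienyl bromo enol
Product: 15 1-benzoyl-3-bromo-5-geranyl-2-hydroxy-8,8-dimethyl-7-endo-prenylbicyclo[3.3.1]non-2-ene-4,9-dione
Conditions: H2 (4 atm), (η6-naphthalene)Cr(CO)3 (15 mol%), THF, 40 °C
Reagents that add atoms: none
Why: The Cr(CO)3 fragment hydrogenates only the s-cis 1,3-diene, in 1,4 fashion, to the trisubstituted alkene and leaves isolated alkenes, ketones and the C–Br bond alone (chromium-catalysed 1,4-hydrogenation of dienes); the E isomer reacts fastest and the Z isomer, which reaches the s-cis form less easily, needs a longer reaction time.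

Step 9
Reactants: 15 7-endo-prenyl bromo enol; 16 tributyl(3-methylbut-2-en-1-yl)stannane
Product: 17 1-benzoyl-5-geranyl-2-hydroxy-8,8-dimethyl-3-prenyl-7-endo-prenylbicyclo[3.3.1]non-2-ene-4,9-dione
Conditions: Pd2(dba)3 (5 mol%), P(2-furyl)3 (20 mol%), NMP, 50 °C
Reagents that add atoms: none
Why: Stille coupling of the 2-bromo-1,3-diketone enol (an α-bromo enone) with the allylstannane joins the unsubstituted allyl terminus to C3 and gives the linear prenyl group; no stereocenter changes.

Step 10
Reactants: 17 3,7-diprenyl enol
Product: 18 CNP0155129.1 (target)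
Conditions: 4CzIPN (2 mol%), 2,4,6-triisopropylbenzenethiol (10 mol%), 2,6-lutidine (20 mol%), PhCF3 (5 mM), 450 nm LEDs, 25 °C
Reagents that add atoms: none
Why: Proposed new method: photoexcited 4CzIPN oxidizes the enolate of 17 to the electrophilic C3 radical, which can reach only the endo C7 prenyl group and adds 7-exo to its CH carbon on the endo face of C3; the resulting tertiary radical closes 5-exo onto the C3 prenyl alkene (cis ring fusion is forced, the envelope transition state keeps the isopropyl group exo), and the last tertiary radical takes a hydrogen atom from the thiol, whose thiyl radical is reduced by the photocatalyst radical anion, so the step is a redox-neutral isomerization that sets C3 and the two new cyclopentane stereocenters. The alkene face attacked in the first closure decides whether the CMe2 carbon ends on the C1 side, as the target requires. The closest known reactions are the oxidative radical cyclization of 1,3-dicarbonyls onto alkenes with trivalent manganese and photoredox–thiol hydrofunctionalization of alkenes.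

## Compound list

1 | 2,4,6-trihydroxybenzophenone | O=C(c1ccccc1)c1c(O)cc(O)cc1O | starting material
2 | geranyl bromide, (2E)-1-bromo-3,7-dimethylocta-2,6-diene | CC(C)=CCC/C(C)=C/CBr | starting material
3 | 3-geranyl-2,4,6-trihydroxybenzophenone | CC(C)=CCC/C(C)=C/Cc1c(O)cc(O)c(C(=O)c2ccccc2)c1O | intermediate
4 | 3-bromo-5-geranyl-2,4,6-trihydroxybenzophenone | CC(C)=CCC/C(C)=C/Cc1c(O)c(Br)c(O)c(C(=O)c2ccccc2)c1O | intermediate
5 | diethyl 2-(propan-2-ylidene)malonate | CCOC(=O)C(=C(C)C)C(=O)OCC | starting material
6 | 2-(propan-2-ylidene)propane-1,3-diol | CC(C)=C(CO)CO | intermediate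
7 | 2-(hydroxymethyl)-3-methylbut-2-en-1-yl acetate | CC(=O)OCC(CO)=C(C)C | intermediate
8 | 2-formyl-3-methylbut-2-en-1-yl acetate | CC(=O)OCC(C=O)=C(C)C | intermediate
9 | 4-benzoyl-2-bromo-6-(2-formyl-3-methylbut-2-en-1-yl)-6-geranyl-3,5-dihydroxycyclohexa-2,4-dien-1-one, C6 quaternary stereocenter as in SMILES | CC(C)=CCC/C(C)=C/C[C@@]1(CC(C=O)=C(C)C)C(=O)C(Br)=C(O)C(C(=O)c2ccccc2)=C1O | intermediate
10 | 1-benzoyl-3-bromo-5-geranyl-2-hydroxy-8,8-dimethyl-4,9-dioxobicyclo[3.3.1]non-2-ene-7-carbaldehyde, formyl endo (toward C3) | CC(C)=CCC/C(C)=C/C[C@@]12C[C@@H](C=O)C(C)(C)[C@](C(=O)c3ccccc3)(C2=O)C(O)=C(Br)C1=O | intermediate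
11 | bromo adamantanol: 1-benzoyl-3-bromo-5-geranyl-8,8-dimethyl-3,7-(hydroxymethano)bicyclo[3.3.1]nonane-2,4,9-trione, hydroxyl on the C6 side of the bridge | CC(C)=CCC/C(C)=C/C[C@@]12C[C@H]3[C@@H](O)[C@@](Br)(C1=O)C(=O)[C@@](C(=O)c1ccccc1)(C2=O)C3(C)C | intermediate
12 | (2-methylallyl)triphenylphosphonium chloride | CC(=C)C[P+](c1ccccc1)(c1ccccc1)c1ccccc1.[Cl-] | starting material
13 | (2-methylallylidene)triphenylphosphorane | CC(=C)C=P(c1ccccc1)(c1ccccc1)c1ccccc1 | intermediate
14 | 1-benzoyl-3-bromo-5-geranyl-2-hydroxy-8,8-dimethyl-7-endo-(3-methylbuta-1,3-dien-1-yl)bicyclo[3.3.1]non-2-ene-4,9-dione (E isomer drawn; E/Z mixture acceptable) | CC(C)=CCC/C(C)=C/C[C@@]12C[C@@H](/C=C/C(C)=C)C(C)(C)[C@](C(=O)c3ccccc3)(C2=O)C(O)=C(Br)C1=O | intermediate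
15 | 1-benzoyl-3-bromo-5-geranyl-2-hydroxy-8,8-dimethyl-7-endo-prenylbicyclo[3.3.1]non-2-ene-4,9-dione | CC(C)=CCC/C(C)=C/C[C@@]12C[C@@H](CC=C(C)C)C(C)(C)[C@](C(=O)c3ccccc3)(C2=O)C(O)=C(Br)C1=O | intermediate
16 | tributyl(3-methylbut-2-en-1-yl)stannane | CCCC[Sn](CCCC)(CCCC)CC=C(C)C | starting material
17 | 1-benzoyl-5-geranyl-2-hydroxy-8,8-dimethyl-3-prenyl-7-endo-prenylbicyclo[3.3.1]non-2-ene-4,9-dione | CC(C)=CCC/C(C)=C/C[C@@]12C[C@@H](CC=C(C)C)C(C)(C)[C@](C(=O)c3ccccc3)(C2=O)C(O)=C(CC=C(C)C)C1=O | intermediate
18 | CNP0155129.1: 1-benzoyl-5-geranyl homoadamantane-2,4,9-trione with a cis-fused 2,2-dimethyl-3-isopropylcyclopentane on the C3–CH bond; CMe2 carbon on the C1 side, isopropyl exo | CC(C)=CCC/C(C)=C/C[C@@]12C[C@H]3C[C@@H]4C(C)(C)[C@@H](C(C)C)C[C@]4(C1=O)C(=O)[C@@](C(=O)c1ccccc1)(C2=O)C3(C)C | target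

## Step count and risks

Total step count: 10. Longest linear sequence: 8 steps (5 → 6 → 7 → 8 → 11 → 14 → 15 → 17 → 18).

**Step 6 (asymmetric annulation).** The bromo arene is not the symmetric type of substrate for which this cascade is established, so the level and sense of induction, C- versus O-alkylation and the aldol closure of the bromo enolate are all untested. The fallback changes the bond-forming mode: setting out from 4 and 8, zerovalent palladium (Pd2(dba)3) with the (R,R)-DACH-phenyl Trost ligand ionizes acetate 8 to a π-allyl complex that C-allylates 4 at the geranyl-bearing carbon (asymmetric dearomative allylic alkylation) to give dienone 9, and CsOH then closes 9 through 10 to 11, where it rejoins the route; new compounds on its way: none F0.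

**Step 9 (Stille prenylation).** The free, acidic enol may protonate the allylstannane or slow oxidative addition, and some branched (reverse-prenyl) product is possible. The fallback sets out from 15: Zn in AcOH removes the bromine to give 1-benzoyl-5-geranyl-2-hydroxy-8,8-dimethyl-7-endo-prenylbicyclo[3.3.1]non-2-ene-4,9-dione F1, which is C-prenylated at C3 with 3-methylbut-2-en-1-yl methyl carbonate and Pd(PPh3)4 (Tsuji–Trost allylation of a cyclic 1,3-diketone) and comes back to the route at 17.

**Step 10 (proposed radical bicyclization).** This step is unprecedented on this substrate class. The thiol may quench the first tertiary radical before the 5-exo closure. The face of the C7 prenyl alkene is under substrate control only: the epimer with the CMe2 carbon on the C5 side may compete or dominate, because the equatorial C8 methyl crowds the C1 side, and the two cage diastereomers would then have to be separated. The fallback sets out from 17 and uses the known oxidative radical cyclization with trivalent manganese, ending by oxidation instead of hydrogen-atom transfer. Mn(OAc)3·2H2O (2.2 equiv) with Cu(OAc)2·H2O (0.1 equiv) in degassed AcOH at 25 °C generates the same C3 radical and the two closures run as above. Divalent copper then oxidizes the last tertiary radical with loss of a methyl hydrogen, giving the isopropenyl analogue of the target, 1-benzoyl-5-geranyl homoadamantane-2,4,9-trione with a cis-fused 2,2-dimethyl-3-(prop-1-en-2-yl)cyclopentane F2. Hydrogenation with RhCl(PPh3)3 and H2 (1 atm) in benzene reduces only this 1,1-disubstituted alkene, leaves the trisubstituted geranyl alkenes alone, and returns to the route at 18.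

## Further compounds

F0 | step 6 | none | none
F1 | step 9 | 1-benzoyl-5-geranyl-2-hydroxy-8,8-dimethyl-7-endo-prenylbicyclo[3.3.1]non-2-ene-4,9-dione | CC(C)=CCC/C(C)=C/C[C@@]12C[C@@H](CC=C(C)C)C(C)(C)[C@](C(=O)c3ccccc3)(C2=O)C(O)=CC1=O
F2 | step 10 | isopropenyl analogue of 18: 1-benzoyl-5-geranyl homoadamantane-2,4,9-trione with a cis-fused 2,2-dimethyl-3-(prop-1-en-2-yl)cyclopentane | CC(C)=CCC/C(C)=C/C[C@@]12C[C@H]3C[C@@H]4C(C)(C)[C@@H](C(C)=C)C[C@]4(C1=O)C(=O)[C@@](C(=O)c1ccccc1)(C2=O)C3(C)C
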